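## Structural features

The target is a C25 alcohol built on a 6-7-7 tricycle. Cyclohexene ring C (C9, C10, C12, C13, C14, C24) is fused through the C9–C24 bond to seven-membered ring B (C6–C9, C24–C26). Ring B shares C6, C26 and C25 with seven-membered ring A (C2–C6, C26, C25), so rings A and B form a bicyclo[4.4.1]undecene with C26 as the one-carbon bridge. The core carries three alkenes: tetrasubstituted C9=C10 (methyl C11), the bridgehead trisubstituted C5=C6, and the exocyclic methylene C2=C1. The side chain adds an E-trisubstituted alkene C19=C20 bearing the primary allylic alcohol C22–O23. Four contiguous stereocenters run C15–C14–C24–C25: C15 lies in the side chain, C14 and C24 are trans on ring C, and the bridgehead hydrogen on C25 is anti to that on C24. The allylic alcohol (ionization, oxidation) and the 1,1-disubstituted and bridgehead alkenes (acid-promoted migration) are fragile, so strong acid and electrophilic oxidants must be avoided late. The real difficulties are the bridgehead alkene inside the bicyclo[4.4.1] unit, the configuration of C25 relative to C24 (uncorrectable once C25 is a bridgehead), and the adjacent pair C14/C15 linking ring C to an acyclic chain, all in a hydrocarbon core with no heteroatom handle. The key step exploits the fact that C15, its methyl C16 and the chain C17–C22 are the skeleton of (S)-citronellal, with C14 as its α-carbon and C24 as its aldehyde carbon. Ring C then lacks only C13, C12, C10 and C9, the four carbons of methyl vinyl ketone, and the annulation leaves an enone with electrophilic C24 and an enolizable C9/C10 unit, the polarity the later bond constructions need.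

## Logic of the disconnections

22 is traced to 21 and 21 to 20 by cutting O23–Si and the C2=C1 bond. These are the two most fragile groups, so they are unveiled last; a carbonyl at C2 also gives the acidity needed earlier at C25. The gain is a ketone with one alkene and one free hydroxyl fewer. The forward demand is methylenation of an enolizable, α-branched ketone and a final neutral desilylation.

20 is opened at C5=C6 to give 19. This is the one ring A bond whose formation also fixes the position of the bridgehead unsaturation. The bridged tricycle becomes a fused bicycle (rings B and C) with two terminal alkenes. The forward metathesis must engage a 1,1-disubstituted alkene, build a bridging seven-membered ring, and leave C9=C10 and C19=C20 alone; C25 must already be correct.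

19 is cut at C2–C3 and leads through 17 to 16. Keeping C2 at the carboxyl oxidation level until this point makes C25 the only acidic carbon in the earlier C–C bond formations. C3–C5 then come from a butenyl Grignard reagent. The forward steps need a single addition to the acyl group and equilibration of C25 to the trans arrangement.

16 is cut at C6–C7 and leads through 15 to 14. An sp2–sp3 coupling between a vinyl bromide at C6 and a borane at C7 closes ring B and leaves the exocyclic methylene that step 15 needs. Ring B is opened to a monocyclic ring C compound with two simple appendages. The forward step needs chemoselective hydroboration of one of four alkenes and a seven-membered ring closure.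

14 is cut at C25–C26 to give 13. C25 is the unique enolizable carbon, and C26, C6 and the sacrificial methylene arrive together in one purchased three-carbon dihalide. The demand is monoalkylation; no stereocontrol is asked for here.

13 is cut at C10–C11 and, through 12, at the C10–O bond of 11. An enol derivative of defined regiochemistry is the only reliable way to place the tetrasubstituted alkene at C9=C10. The methyl group comes from a methylzinc reagent. The forward steps must sulfonylate the dienolate without proton transfer and couple at a hindered triflate beside an ester.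

11 is cut at C24–C25 to give 10. The enone makes C24 electrophilic, and a ketene silyl acetal delivers C25 and C2 while trapping the enol at C9=C10. The cut removes the C24 stereocenter and two carbons. The forward addition must be 1,4-selective and occur anti to the substituent on C14.

10 is cut at C8–C9 and, through 9, at the C9–iodine bond of 8. The α-carbon of the enone is the one position that can be halogenated selectively, and a vinyl group is the smallest unit that supplies C8 and C7 and later a nucleophilic C7. This returns to the annulation product. The coupling must not move the C9=C24 alkene or epimerize C14.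

8 is cut at C9–C24 and C13–C14 and leads through 7 to 5 and 6. These two bonds are what an enamine Michael addition and an aldol condensation make, and the cut removes ring C and the C14 stereocenter at once. The gain is two acyclic components, one from the chiral pool. The forward step must impose the C14 configuration against the bias of C15 and close the ring without epimerization.

5 is traced through 4, 3 and 2 to 1 by removing the silyl group, the oxygen on C22 and the acetal. Citronellal already holds C15 in the right configuration and every carbon of the side chain. The forward steps need oxidation of only the methyl group trans to the chain, and release of the aldehyde without loss of the silyl ether or cyclization.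

## Other disconnections considered

Alternative 1: The cut is the C7–C8 bond of ring B, from sulfone A2 back to A1. In A1 ring A is complete (C2 methylene, methyl carbonate on C5, exocyclic C6=C7) and is joined through C25–C24 to ring C, which carries a phenylsulfonylmethyl group (C8) on C9. In the forward step zerovalent palladium, for example Pd(PPh3)4, would ionize the carbonate of A1 to an allyl complex over C5–C6–C7. The deprotonated sulfone carbon C8 would bond to C7, closing ring B and leaving the alkene at C5=C6 in A2.
- In its favour: the bridgehead alkene arises by allylic transposition in an irreversible C–C bond formation under mild conditions. Ring A is made beforehand in an unbridged setting, and the C2 methylene can already be present, so no late olefination is needed.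
- Against it here: C8 is seven atoms from both allyl termini, so attack at C5 would give an isomeric bridged ring that keeps the exocyclic alkene; only the steric preference for the primary terminus favours C7. A monosulfone anion is a hard nucleophile at the limit of palladium-allyl chemistry. A1 needs a carbonate-bearing carbon and a sulfone that must be installed and removed, and reductive cleavage of the allylic sulfone in A2 could shift the C9=C10 bond. C25 would sit on a single bond between two rings, where a thermodynamic preference is weaker than in 19.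
- Comparison: in structure both plans grow from enone 8 and differ in the order of ring closure (A then B there, B then A here). In mechanism an ionic allylation replaces the ruthenium-catalysed metathesis of step 15. On fixing the position of the bridgehead alkene the alternative is the equal of the chosen plan. On making the bridging event irreversible it is the better one. On step economy it is weaker, by an estimated three to five operations for sulfone and carbonate handling.

Alternative 2: The cut is C25–C26 and C3–C4 together, from ketone A4 back to chloromethyl ketone A3. A3 is a ring C compound with a CH2C(=O)CH2Cl arm on C24 and a 3-methylenepent-4-enyl arm on C9. In the forward step base in a polar medium (Et3N with LiClO4 in ether, or NaOCH2CF3 in trifluoroethanol) would ionize A3 to the oxyallyl cation C25–C2(O)–C3. This would add across the diene C26=C6–C5=C4 in a type 2 intramolecular (4+3) cycloaddition, giving A4 with rings A and B and the bridgehead alkene in one operation.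
- In its favour: two rings and two C–C bonds form in one step. Both reacting units are easy to reach from 13. A4 is the tert-butyldimethylsilyl analogue of 20, so the endgame is identical.
- Against it here: C25 becomes a bridgehead the moment it is created next to C24, so its configuration rests on the facial preference of a flexible four-atom tether and cannot be corrected. The cationic terminus C25 is homoallylic to the electron-rich C9=C10 bond, and the medium must not ionize the allylic silyl ether. Favorskii rearrangement and solvent capture compete when ring closure is slow.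
- Comparison: in structure the two plans meet at the same tricyclic ketone. In mechanism a cationic cycloaddition replaces two neutral catalytic couplings. On step economy and bond economy the alternative is the better plan, by about two steps counted from 13. On the endgame it is the equal. On control of C25 the chosen plan is safer, because 19 is equilibrated to the trans arrangement before ring A is closed. The cycloaddition is therefore kept in reserve as the fallback for step 15.

Alternative 3: The cut is the C9=C10 double bond, from A6 back to the 1,6-diketone A5. A5 is a bicyclo[4.4.1]undecenone (C9 ketone in ring B, C2 methylene and C5=C6 in place) carrying on C24 the open chain C14–C13–C12–C10(=O)–C11 and the side chain. In the forward step low-valent titanium (TiCl3 reduced by a zinc–copper couple, refluxing dimethoxyethane) would couple the two carbonyl groups of A5 and close ring C as the tetrasubstituted alkene of A6.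
- In its favour: carbonyl coupling to a six-membered tetrasubstituted alkene is among the most dependable uses of the McMurry reaction. The alkene position and the C11 methyl are delivered without any enolate regiochemistry. The last ring to close is unstrained.
- Against it here: with ring C formed last, C14 cannot be set by an annulation. It would have to be created, together with C24 (α to the C9 ketone and epimerizable), on the periphery of a preformed bridged bicycle by an intermolecular bond formation with weak control. The bridged core must be built first without the conformational help of ring C. A5 is prone to aldol reactions, and the reducing, Lewis acidic medium at reflux would test the allylic silyl ether.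
- Comparison: in structure the order is reversed (bridged bicycle first, ring C last). In mechanism a stoichiometric reductive coupling replaces the sequence of steps 8 to 10. On the construction of C9=C10 the alternative is the better plan (one step against three). On the reliability of the final ring closure it is also the better. On the C14/C15 pair and on overall length it is weaker, since the stereocenters fixed here in steps 5 and 8 would each need a separate solution.

Key step: step 5

Assumption: the small carbon sources used as reagents (potassium vinyltrifluoroborate, 1-(tert-butyldimethylsilyloxy)-1-methoxyethene, methylzinc chloride, 2,3-dibromopropene, 3-butenylmagnesium bromide, methyltriphenylphosphonium bromide) are purchased.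

Two corrections are built into the route:
- The aldol closure of ring C is 6-(enolendo)-exo-trig, not enolexo, because the enolate bond C9=C10 becomes part of the ring.
- O23 is carried as a tert-butyldiphenylsilyl (TBDPS) ether. A tert-butyldimethylsilyl ether would be at risk when the aldehyde is released with acid (step 4) and when the enol silyl ether is cleaved with fluoride (step 9). The skeletons of precursor 5 and annulation product 8 are unchanged.

In the step names, R* is the side chain (2S,5E)-7-[(tert-butyldiphenylsilyl)oxy]-6-methylhept-5-en-2-yl, attached through its C2 (C15 of the target).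

## Steps

Step 1
Reactants: 1 (S)-(−)-citronellal
Product: 2 (6S)-8,8-dimethoxy-2,6-dimethyloct-2-ene
Conditions: HC(OMe)3, MeOH, PPTS (cat.), 23 °C
Reagents that add atoms: trimethyl orthoformate, COC(OC)OC
Why: Acid-catalysed acetalization with an orthoester as dehydrating agent; the weak acid masks the aldehyde before it can undergo the carbonyl-ene cyclization typical of citronellal. The C15 stereocenter is β to the carbonyl and untouched.

Step 2
Reactants: 2 (6S)-8,8-dimethoxy-2,6-dimethyloct-2-ene
Product: 3 (2E,6S)-8,8-dimethoxy-2,6-dimethyloct-2-en-1-ol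
Conditions: SeO2 (0.3 equiv), t-BuOOH (anhydrous, decane), salicylic acid (cat.), CH2Cl2, 0→23 °C
Reagents that add atoms: tert-butyl hydroperoxide, CC(C)(C)OO; selenium dioxide, O=[Se]=O
Why: Selenium dioxide allylic oxidation (ene reaction, then [2,3]-sigmatropic shift) attacks the more substituted alkene terminus and there the methyl group trans to the chain, so the E-allylic alcohol results with the alkene geometry retained. t-BuOOH keeps SeO2 catalytic, and the run is stopped before over-oxidation to the enal becomes important.

Step 3
Reactants: 3 (2E,6S)-8,8-dimethoxy-2,6-dimethyloct-2-en-1-ol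
Product: 4 tert-butyl{[(2E,6S)-8,8-dimethoxy-2,6-dimethyloct-2-en-1-yl]oxy}diphenylsilane
Conditions: TBDPSCl, imidazole, CH2Cl2, 0→23 °C
Reagents that add atoms: tert-butyldiphenylsilyl chloride, CC(C)(C)[Si](Cl)(c1ccccc1)c1ccccc1
Why: Silylation of a primary alcohol with a silyl chloride and imidazole. TBDPS is preferred to TBS because it must survive acidic release of the aldehyde, a silyl triflate, suspended CsF and several organometallic reagents before step 17.

Step 4
Reactants: 4 tert-butyl{[(2E,6S)-8,8-dimethoxy-2,6-dimethyloct-2-en-1-yl]oxy}diphenylsilane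
Product: 5 (3S,6E)-8-[(tert-butyldiphenylsilyl)oxy]-3,7-dimethyloct-6-enal
Conditions: PPTS, acetone/H2O (10:1), 50 °C
Reagents that add atoms: water, O
Why: Mild acid-catalysed acetal hydrolysis; the primary TBDPS ether is stable to PPTS, and the weak acid should not trigger cyclization of the freed aldehyde onto the remote alkene.

Step 5
Reactants: 5 (3S,6E)-8-[(tert-butyldiphenylsilyl)oxy]-3,7-dimethyloct-6-enal; 6 methyl vinyl ketone
Product: 8 (4S)-4-R*-cyclohex-2-en-1-one, via keto aldehyde 7 (not isolated)
Conditions: (S)-2-[diphenyl(trimethylsilyloxy)methyl]pyrrolidine (10 mol%), ethyl 3,4-dihydroxybenzoate (20 mol%), neat, 4 °C; then LiOH, i-PrOH, 23 °C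
Reagents that add atoms: none
Why: The amine condenses with 5 to an E-enamine whose face syn to the diphenyl(silyloxy)methyl group is blocked, so C14 adds to the terminal carbon of 6 (C13) from the open face while the catechol activates the enone by hydrogen bonding; hydrolysis of the iminium ion releases 7 and the catalyst. The closest known reaction type is the amine-catalysed Michael addition of aldehydes to vinyl ketones followed by base-mediated aldol condensation to 4-substituted cyclohex-2-enones. LiOH then forms the methyl ketone enolate at C9, which closes ring C by 6-(enolendo)-exo-trig aldol addition to the aldehyde carbon C24, and E1cB loss of water gives the enone. The new stereocenter C14 is set under catalyst control; the shielding model that accounts for related additions with this catalyst family predicts the (S) configuration with the (S)-catalyst, which is the one required. The selectivity needed is facial selectivity at C14 against the weak 1,2-bias of C15, and it is secured by the reagent and not by the substrate; C15 is β to the carbonyl and is never enolized. In the aldol stage only attack by C9 is productive, since the enolate at C12 could only form a four-membered ring. The mild hydroxide/isopropanol medium should keep the α-branched aldehyde and the γ-center of the enone from epimerizing.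

Step 6
Reactants: 8 (4S)-4-R*-cyclohex-2-en-1-one
Product: 9 (4S)-2-iodo-4-R*-cyclohex-2-en-1-one
Conditions: iodine, pyridine, CH2Cl2, 0→23 °C
Reagents that add atoms: iodine, [I][I]
Why: α-Iodination of a cyclic enone by conjugate addition of pyridine, iodination of the transient enolate at C9 and E1cB loss of pyridine. C14 is not enolized under these weakly basic conditions, and the isolated alkene adds iodine only reversibly.

Step 7
Reactants: 9 (4S)-2-iodo-4-R*-cyclohex-2-en-1-one
Product: 10 (4S)-2-ethenyl-4-R*-cyclohex-2-en-1-one
Conditions: CH2=CHBF3K, PdCl2(dppf) (5 mol%), Cs2CO3, THF/H2O, 60 °C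
Reagents that add atoms: potassium vinyltrifluoroborate, C=C[B-](F)(F)F.[K+]
Why: Suzuki–Miyaura coupling: zerovalent palladium inserts readily into the electron-poor carbon–iodine bond at C9 and the vinyl group is transferred from boron; the carbonate base is too weak to deprotonate C14. The 2-vinyl enone is used at once because it can dimerize by Diels–Alder reaction.

Step 8
Reactants: 10 (4S)-2-ethenyl-4-R*-cyclohex-2-en-1-one
Product: 11 methyl 2-[(1S,6S)-3-[(tert-butyldimethylsilyl)oxy]-2-ethenyl-6-R*-cyclohex-2-en-1-yl]acetate
Conditions: CH2=C(OMe)OTBS, TBSOTf (10 mol%), CH2Cl2, −78 °C; Et3N quench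
Reagents that add atoms: 1-(tert-butyldimethylsilyloxy)-1-methoxyethene, C=C(OC)O[Si](C)(C)C(C)(C)C
Why: Mukaiyama–Michael addition under silyl triflate catalysis: the silylated enone is attacked at C24 and the silyl group ends on the enol oxygen, so the dienol ether C7=C8–C9=C10–O is obtained with its regiochemistry intact. C24 is set by approach anti to the branched substituent on C14, giving the trans relationship of C25 and C15 required in the target.

Step 9
Reactants: 11 methyl 2-[(1S,6S)-3-[(tert-butyldimethylsilyl)oxy]-2-ethenyl-6-R*-cyclohex-2-en-1-yl]acetate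
Product: 12 methyl 2-[(1S,6S)-2-ethenyl-6-R*-3-{[(trifluoromethyl)sulfonyl]oxy}cyclohex-2-en-1-yl]acetate
Conditions: CsF, PhNTf2, DME, 23 °C
Reagents that add atoms: N-phenylbis(trifluoromethanesulfonimide), O=S(=O)(N(c1ccccc1)S(=O)(=O)C(F)(F)F)C(F)(F)F
Why: Fluoride cleaves the enol silyl ether to the cesium dienolate, which is sulfonylated on oxygen by PhNTf2 faster than it can exchange protons, so the triflate keeps the C9=C10 position. The much less acidic ester and the alkyl TBDPS ether should be inert to suspended CsF.

Step 10
Reactants: 12 methyl 2-[(1S,6S)-2-ethenyl-6-R*-3-{[(trifluoromethyl)sulfonyl]oxy}cyclohex-2-en-1-yl]acetate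
Product: 13 methyl 2-[(1S,6S)-2-ethenyl-3-methyl-6-R*-cyclohex-2-en-1-yl]acetate
Conditions: MeZnCl, Pd(PPh3)4 (5 mol%), THF, 50 °C
Reagents that add atoms: methylzinc chloride, C[Zn]Cl
Why: Negishi coupling of an alkenyl triflate: oxidative addition of zerovalent palladium, transmetalation and reductive elimination place C11 on C10 and fix the tetrasubstituted C9=C10 alkene. Methylzinc chloride does not attack the ester.

Step 11
Reactants: 13 methyl 2-[(1S,6S)-2-ethenyl-3-methyl-6-R*-cyclohex-2-en-1-yl]acetate
Product: 14 methyl (2RS)-4-bromo-2-[(1R,6S)-2-ethenyl-3-methyl-6-R*-cyclohex-2-en-1-yl]pent-4-enoate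
Conditions: LiN(iPr)2, THF, −78 °C; 2,3-dibromopropene, DMPU, −78→−30 °C
Reagents that add atoms: 2,3-dibromopropene, C=C(Br)CBr
Why: SN2 alkylation of the lithium ester enolate, the only carbon acid in 13, by the allylic bromide; the vinylic bromide is inert. The configuration at C25 is not controlled here and need not be, because it is equilibrated in step 14.

Step 12
Reactants: 14 methyl (2RS)-4-bromo-2-[(1R,6S)-2-ethenyl-3-methyl-6-R*-cyclohex-2-en-1-yl]pent-4-enoate
Product: 16 methyl (4S,4aR,5RS)-1-methyl-7-methylidene-4-R*-3,4,4a,5,6,7,8,9-octahydro-2H-benzo[7]annulene-5-carboxylate, via B-alkyl-9-borabicyclononane 15 (not isolated)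
Conditions: 9-BBN, THF, 0→23 °C; then PdCl2(dppf) (10 mol%), AsPh3, Cs2CO3, DMF/THF/H2O, 50 °C, slow addition (final 2 mM)
Reagents that add atoms: none
Why: Hydroboration then intramolecular B-alkyl Suzuki–Miyaura coupling: 9-BBN adds to the terminal carbon C7 of the monosubstituted alkene much faster than to the bromoalkene or the trisubstituted side-chain alkene, and after base activation the alkyl group is transferred to the vinylpalladium bromide formed at C6, closing ring B with an exocyclic methylene on C6. The bidentate dppf ligand suppresses β-hydride elimination, and slow addition under dilution favours cyclization over oligomerization.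

Step 13
Reactants: 16 methyl (4S,4aR,5RS)-1-methyl-7-methylidene-4-R*-3,4,4a,5,6,7,8,9-octahydro-2H-benzo[7]annulene-5-carboxylate
Product: 17 (4S,4aR,5RS)-N-methoxy-N,1-dimethyl-7-methylidene-4-R*-3,4,4a,5,6,7,8,9-octahydro-2H-benzo[7]annulene-5-carboxamide
Conditions: MeNH(OMe)·HCl, i-PrMgCl, THF, −20→0 °C
Reagents that add atoms: N,O-dimethylhydroxylamine hydrochloride, CNOC.Cl
Why: Acyl substitution of the ester by the magnesium amide formed from the hydroxylamine salt and i-PrMgCl gives the N-methoxy-N-methylamide (Weinreb amide), which allows a single Grignard addition in step 14.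

Step 14
Reactants: 17 (4S,4aR,5RS)-N-methoxy-N,1-dimethyl-7-methylidene-4-R*-3,4,4a,5,6,7,8,9-octahydro-2H-benzo[7]annulene-5-carboxamide
Product: 19 1-[(4S,4aR,5S)-1-methyl-7-methylidene-4-R*-3,4,4a,5,6,7,8,9-octahydro-2H-benzo[7]annulen-5-yl]pent-4-en-1-one, via C25-epimeric ketones 18 (not isolated)
Conditions: CH2=CHCH2CH2MgBr, THF, 0 °C; aq NH4Cl; then DBU, CH2Cl2, 23 °C
Reagents that add atoms: 3-butenylmagnesium bromide, C=CCC[Mg]Br
Why: Grignard addition to the N-methoxy-N-methylamide stops at the chelated tetrahedral adduct, which gives the ketone only on work-up. DBU then equilibrates the C25 epimers through the C2 enolate; the isomer with the acyl group pseudo-equatorial and trans to the ring C bond at C24 should predominate. This is the required configuration and must be secured here, because C25 cannot be corrected once it is a bridgehead.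

Step 15
Reactants: 19 1-[(4S,4aR,5S)-1-methyl-7-methylidene-4-R*-3,4,4a,5,6,7,8,9-octahydro-2H-benzo[7]annulen-5-yl]pent-4-en-1-one
Product: 20 (1S,2R,3S,10Z)-6-methyl-3-R*-tricyclo[8.4.1.0^{2,7}]pentadeca-6,10-dien-14-one
Conditions: second-generation Grubbs catalyst RuCl2(=CHPh)(H2IMes)(PCy3) (10 mol%), 1,4-benzoquinone (10 mol%), toluene (1 mM), 80 °C
Reagents that add atoms: none
Why: Ring-closing metathesis: the ruthenium alkylidene forms at the terminal alkene (C5) and adds to the 1,1-disubstituted C6 methylene, releasing ethylene and closing ring A as a cis-cycloheptene whose alkene is the bridgehead C5=C6 bond; bridgehead alkenes of medium bridged bicycles are known to be accessible this way. The tetrasubstituted C9=C10 and the trisubstituted side-chain alkene are too hindered to compete, dilution disfavours cross-metathesis, and benzoquinone suppresses alkene migration.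

Step 16
Reactants: 20 (1S,2R,3S,10Z)-6-methyl-3-R*-tricyclo[8.4.1.0^{2,7}]pentadeca-6,10-dien-14-one
Product: 21 tert-butyl({(2E,6S)-2-methyl-6-[(1S,2R,3S,10Z)-6-methyl-14-methylidenetricyclo[8.4.1.0^{2,7}]pentadeca-6,10-dien-3-yl]hept-2-en-1-yl}oxy)diphenylsilane
Conditions: Ph3PCH3Br, KOtBu, THF, 0→50 °C
Reagents that add atoms: methyltriphenylphosphonium bromide, C[P+](c1ccccc1)(c1ccccc1)c1ccccc1.[Br-]
Why: Wittig methylenation with the unstabilized ylide converts the C2 ketone into the exocyclic methylene C1. The only α-stereocenter, C25, is a bridgehead and cannot epimerize.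

Step 17
Reactants: 21 tert-butyl({(2E,6S)-2-methyl-6-[(1S,2R,3S,10Z)-6-methyl-14-methylidenetricyclo[8.4.1.0^{2,7}]pentadeca-6,10-dien-3-yl]hept-2-en-1-yl}oxy)diphenylsilane
Product: 22 (2E,6S)-2-methyl-6-[(1S,2R,3S,10Z)-6-methyl-14-methylidenetricyclo[8.4.1.0^{2,7}]pentadeca-6,10-dien-3-yl]hept-2-en-1-ol (CNP0289180.1)
Conditions: Bu4NF, THF, 0→23 °C
Reagents that add atoms: none
Why: Fluoride-mediated cleavage of the silyl ether; the neutral conditions spare the acid-sensitive exocyclic and bridgehead alkenes and the allylic alcohol.

## Compound list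

1 | (S)-(−)-citronellal, (3S)-3,7-dimethyloct-6-enal | O=CC[C@@H](C)CCC=C(C)C | starting material
2 | (6S)-8,8-dimethoxy-2,6-dimethyloct-2-ene | COC(OC)C[C@@H](C)CCC=C(C)C | intermediate
3 | (2E,6S)-8,8-dimethoxy-2,6-dimethyloct-2-en-1-ol | COC(OC)C[C@@H](C)CC/C=C(\C)CO | intermediate
4 | tert-butyl{[(2E,6S)-8,8-dimethoxy-2,6-dimethyloct-2-en-1-yl]oxy}diphenylsilane | COC(OC)C[C@@H](C)CC/C=C(\C)CO[Si](c1ccccc1)(c1ccccc1)C(C)(C)C | intermediate
5 | (3S,6E)-8-[(tert-butyldiphenylsilyl)oxy]-3,7-dimethyloct-6-enal | O=CC[C@@H](C)CC/C=C(\C)CO[Si](c1ccccc1)(c1ccccc1)C(C)(C)C | intermediate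
6 | methyl vinyl ketone (but-3-en-2-one) | CC(=O)C=C | starting material
7 | (2S)-2-[(2S,5E)-7-[(tert-butyldiphenylsilyl)oxy]-6-methylhept-5-en-2-yl]-5-oxohexanal | CC(=O)CC[C@@H]([C@@H](C)CC/C=C(\C)CO[Si](c1ccccc1)(c1ccccc1)C(C)(C)C)C=O | intermediate
8 | (4S)-4-[(2S,5E)-7-[(tert-butyldiphenylsilyl)oxy]-6-methylhept-5-en-2-yl]cyclohex-2-en-1-one | O=C1CC[C@@H]([C@@H](C)CC/C=C(\C)CO[Si](c2ccccc2)(c2ccccc2)C(C)(C)C)C=C1 | intermediate
9 | (4S)-4-[(2S,5E)-7-[(tert-butyldiphenylsilyl)oxy]-6-methylhept-5-en-2-yl]-2-iodocyclohex-2-en-1-one | O=C1CC[C@@H]([C@@H](C)CC/C=C(\C)CO[Si](c2ccccc2)(c2ccccc2)C(C)(C)C)C=C1I | intermediate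
10 | (4S)-4-[(2S,5E)-7-[(tert-butyldiphenylsilyl)oxy]-6-methylhept-5-en-2-yl]-2-ethenylcyclohex-2-en-1-one | O=C1CC[C@@H]([C@@H](C)CC/C=C(\C)CO[Si](c2ccccc2)(c2ccccc2)C(C)(C)C)C=C1C=C | intermediate
11 | methyl 2-[(1S,6S)-3-[(tert-butyldimethylsilyl)oxy]-6-[(2S,5E)-7-[(tert-butyldiphenylsilyl)oxy]-6-methylhept-5-en-2-yl]-2-ethenylcyclohex-2-en-1-yl]acetate | CC(C)(C)[Si](C)(C)OC1=C(C=C)[C@@H](CC(=O)OC)[C@H]([C@@H](C)CC/C=C(\C)CO[Si](c2ccccc2)(c2ccccc2)C(C)(C)C)CC1 | intermediate
12 | methyl 2-[(1S,6S)-6-[(2S,5E)-7-[(tert-butyldiphenylsilyl)oxy]-6-methylhept-5-en-2-yl]-2-ethenyl-3-{[(trifluoromethyl)sulfonyl]oxy}cyclohex-2-en-1-yl]acetate | FC(F)(F)S(=O)(=O)OC1=C(C=C)[C@@H](CC(=O)OC)[C@H]([C@@H](C)CC/C=C(\C)CO[Si](c2ccccc2)(c2ccccc2)C(C)(C)C)CC1 | intermediate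
13 | methyl 2-[(1S,6S)-6-[(2S,5E)-7-[(tert-butyldiphenylsilyl)oxy]-6-methylhept-5-en-2-yl]-2-ethenyl-3-methylcyclohex-2-en-1-yl]acetate | CC1=C(C=C)[C@@H](CC(=O)OC)[C@H]([C@@H](C)CC/C=C(\C)CO[Si](c2ccccc2)(c2ccccc2)C(C)(C)C)CC1 | intermediate
14 | methyl (2RS)-4-bromo-2-[(1R,6S)-6-[(2S,5E)-7-[(tert-butyldiphenylsilyl)oxy]-6-methylhept-5-en-2-yl]-2-ethenyl-3-methylcyclohex-2-en-1-yl]pent-4-enoate (both C25 epimers) | CC1=C(C=C)[C@@H](C(CC(Br)=C)C(=O)OC)[C@H]([C@@H](C)CC/C=C(\C)CO[Si](c2ccccc2)(c2ccccc2)C(C)(C)C)CC1 | intermediate
15 | methyl (2RS)-2-[(1R,6S)-2-[2-(9-borabicyclo[3.3.1]nonan-9-yl)ethyl]-6-[(2S,5E)-7-[(tert-butyldiphenylsilyl)oxy]-6-methylhept-5-en-2-yl]-3-methylcyclohex-2-en-1-yl]-4-bromopent-4-enoate | CC1=C(CCB2C3CCCC2CCC3)[C@@H](C(CC(Br)=C)C(=O)OC)[C@H]([C@@H](C)CC/C=C(\C)CO[Si](c2ccccc2)(c2ccccc2)C(C)(C)C)CC1 | intermediate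
16 | methyl (4S,4aR,5RS)-4-[(2S,5E)-7-[(tert-butyldiphenylsilyl)oxy]-6-methylhept-5-en-2-yl]-1-methyl-7-methylidene-3,4,4a,5,6,7,8,9-octahydro-2H-benzo[7]annulene-5-carboxylate (both C25 epimers) | CC1=C2CCC(=C)CC(C(=O)OC)[C@H]2[C@H]([C@@H](C)CC/C=C(\C)CO[Si](c3ccccc3)(c3ccccc3)C(C)(C)C)CC1 | intermediate
17 | (4S,4aR,5RS)-4-[(2S,5E)-7-[(tert-butyldiphenylsilyl)oxy]-6-methylhept-5-en-2-yl]-N-methoxy-N,1-dimethyl-7-methylidene-3,4,4a,5,6,7,8,9-octahydro-2H-benzo[7]annulene-5-carboxamide (both C25 epimers) | CC1=C2CCC(=C)CC(C(=O)N(C)OC)[C@H]2[C@H]([C@@H](C)CC/C=C(\C)CO[Si](c3ccccc3)(c3ccccc3)C(C)(C)C)CC1 | intermediate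
18 | 1-[(4S,4aR,5RS)-4-[(2S,5E)-7-[(tert-butyldiphenylsilyl)oxy]-6-methylhept-5-en-2-yl]-1-methyl-7-methylidene-3,4,4a,5,6,7,8,9-octahydro-2H-benzo[7]annulen-5-yl]pent-4-en-1-one (both C25 epimers) | CC1=C2CCC(=C)CC(C(=O)CCC=C)[C@H]2[C@H]([C@@H](C)CC/C=C(\C)CO[Si](c3ccccc3)(c3ccccc3)C(C)(C)C)CC1 | intermediate
19 | 1-[(4S,4aR,5S)-4-[(2S,5E)-7-[(tert-butyldiphenylsilyl)oxy]-6-methylhept-5-en-2-yl]-1-methyl-7-methylidene-3,4,4a,5,6,7,8,9-octahydro-2H-benzo[7]annulen-5-yl]pent-4-en-1-one | CC1=C2CCC(=C)C[C@H](C(=O)CCC=C)[C@H]2[C@H]([C@@H](C)CC/C=C(\C)CO[Si](c3ccccc3)(c3ccccc3)C(C)(C)C)CC1 | intermediate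
20 | (1S,2R,3S,10Z)-3-[(2S,5E)-7-[(tert-butyldiphenylsilyl)oxy]-6-methylhept-5-en-2-yl]-6-methyltricyclo[8.4.1.0^{2,7}]pentadeca-6,10-dien-14-one | O=C1CCC=C2CCC3=C(C)CC[C@@H]([C@@H](C)CC/C=C(\C)CO[Si](c4ccccc4)(c4ccccc4)C(C)(C)C)[C@@H]3[C@@H]1C2 | intermediate
21 | tert-butyl({(2E,6S)-2-methyl-6-[(1S,2R,3S,10Z)-6-methyl-14-methylidenetricyclo[8.4.1.0^{2,7}]pentadeca-6,10-dien-3-yl]hept-2-en-1-yl}oxy)diphenylsilane | C=C1CCC=C2CCC3=C(C)CC[C@@H]([C@@H](C)CC/C=C(\C)CO[Si](c4ccccc4)(c4ccccc4)C(C)(C)C)[C@@H]3[C@@H]1C2 | intermediate
22 | (2E,6S)-2-methyl-6-[(1S,2R,3S,10Z)-6-methyl-14-methylidenetricyclo[8.4.1.0^{2,7}]pentadeca-6,10-dien-3-yl]hept-2-en-1-ol | C=C1CCC=C2CCC3=C(C)CC[C@@H]([C@@H](C)CC/C=C(\C)CO)[C@@H]3[C@@H]1C2 | target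

## Step count and least certain steps

Total step count: 17 steps. Longest linear sequence: 17 steps, from 1 to 22; 6 and all other carbon sources enter this single line as purchased reagents.

**Step 5 (key step).** What may go wrong: facial control in the enamine addition may be lost if the catalyst and the resident C15 center are mismatched, or C14 may partly epimerize through enolization of the α-branched aldehyde before the aldol closure. Fallback (auxiliary-controlled alkylation in place of the catalytic Michael addition): setting out from 5, condensation with (R)-1-amino-2-(methoxymethyl)pyrrolidine would give the RAMP hydrazone F1. Deprotonation with LiN(iPr)2 and alkylation of the azaenolate with 2-(2-bromoethyl)-2-methyl-1,3-dioxolane, a masked form of 6, would give the C14-alkylated hydrazone F2, the auxiliary shielding one face of the azaenolate. Aqueous oxalic acid followed by PPTS in wet acetone would remove hydrazine and ketal and return to the route at 7, which is cyclized with LiOH as in step 5.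

**Step 8.** What may go wrong: conjugate addition at C24, flanked by the α-vinyl group and the branched substituent on C14, may be slow, so that Diels–Alder dimerization of the vinyl enone or protodesilylation of the dienol ether takes over. Fallback (vinyl group built after the conjugate addition): setting out from 8, the same ketene silyl acetal would add to the unhindered enone to give the silyl enol ether F3. A TiCl4-mediated Mukaiyama aldol addition to acetaldehyde would give the β-hydroxy ketone F4, and mesylation–elimination (MsCl, Et3N; DBU) the ethylidene ketone F5. Tf2O with 2,6-di-tert-butyl-4-methylpyridine would then convert this enone, by O-sulfonylation and loss of a γ-proton from the ethylidene methyl group, into the through-conjugated dienyl triflate, returning to the route at 12.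

**Step 12.** What may go wrong: intermolecular coupling, protodeboronation or β-hydride elimination may outrun the seven-membered ring closure, because the alkylpalladium intermediate must adopt a strained conformation to reach C6. Fallback (ring B closed at C25–C26 by enolate alkylation): setting out from 13, hydroboration with 9-BBN would give the alkylborane F6. Intermolecular coupling (PdCl2(dppf), Cs2CO3) with 2-bromoallyl tert-butyldimethylsilyl ether would give the silyl ether F7. PPTS in methanol would free the allylic alcohol F8 without touching the TBDPS ether, and MsCl/Et3N then LiBr would give the allylic bromide F9. KN(SiMe3)2 under dilution would close ring B by 7-exo-tet alkylation of the ester enolate, returning to the route at 16.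

**Step 14.** What may go wrong: the equilibration may stop at a ratio that does not favour the trans epimer enough, since the energy gap between a pseudo-equatorial and a pseudo-axial acyl group on a flexible seven-membered ring is modest. Fallback (C25 fixed kinetically by an auxiliary before ring B is closed): setting out from 13, saponification with LiOH would give the acid F10. Its pivaloyl mixed anhydride and lithiated (S)-4-benzyl-1,3-oxazolidin-2-one would give the imide F11. NaN(SiMe3)2 and 2,3-dibromopropene would alkylate the chelated Z-enolate from the face away from the benzyl group to give the alkylated imide F12 with the (S) configuration at C25. AlMe3 with MeNH(OMe)·HCl would exchange the auxiliary for the N-methoxy-N-methylamide F13. Hydroboration to the alkylborane F14 and ring closure as in step 12 would give the single-epimer bicyclic amide F15, and CH2=CHCH2CH2MgBr would return to the route at 19.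

**Step 15.** What may go wrong: the ruthenium alkylidene may fail to engage the 1,1-disubstituted C6 methylene in the conformation needed for bridging, so that oligomerization by cross-metathesis or slow involvement of the side-chain alkene takes over. Fallback (rings A and B by cycloaddition): setting out from 13, the alkylborane F6 would be coupled with 2-chloro-1,3-butadiene (Pd(OAc)2, a dialkylbiarylphosphine, K3PO4) to the diene ester F16. Chloromethyllithium, generated from chloroiodomethane and MeLi·LiBr at −78 °C, would convert the ester into the chloromethyl ketone F17. Ionization with Et3N and LiClO4 would trigger the type 2 intramolecular (4+3) cycloaddition discussed as Alternative 2 and return to the route at 20. The price is that C25 would then be set by the facial selectivity of the cycloaddition.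

## Further compounds

F1 | step 5 | RAMP hydrazone of 5, (E)-N-[(2R)-2-(methoxymethyl)pyrrolidin-1-yl]imine of (3S,6E)-8-[(tert-butyldiphenylsilyl)oxy]-3,7-dimethyloct-6-enal | COC[C@H]1CCCN1/N=C/C[C@@H](C)CC/C=C(\C)CO[Si](c1ccccc1)(c1ccccc1)C(C)(C)C
F2 | step 5 | RAMP hydrazone of (2S)-2-[(2S,5E)-7-[(tert-butyldiphenylsilyl)oxy]-6-methylhept-5-en-2-yl]-4-(2-methyl-1,3-dioxolan-2-yl)butanal | COC[C@H]1CCCN1/N=C/[C@@H](CCC1(C)OCCO1)[C@@H](C)CC/C=C(\C)CO[Si](c1ccccc1)(c1ccccc1)C(C)(C)C
F3 | step 8 | methyl 2-[(1S,6S)-3-[(tert-butyldimethylsilyl)oxy]-6-[(2S,5E)-7-[(tert-butyldiphenylsilyl)oxy]-6-methylhept-5-en-2-yl]cyclohex-2-en-1-yl]acetate | CC(C)(C)[Si](C)(C)OC1=C[C@@H](CC(=O)OC)[C@H]([C@@H](C)CC/C=C(\C)CO[Si](c2ccccc2)(c2ccccc2)C(C)(C)C)CC1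
F4 | step 8 | methyl 2-[(1S,6S)-6-[(2S,5E)-7-[(tert-butyldiphenylsilyl)oxy]-6-methylhept-5-en-2-yl]-2-(1-hydroxyethyl)-3-oxocyclohexyl]acetate (mixture at C9 and the carbinol carbon) | O=C1C(C(C)O)[C@@H](CC(=O)OC)[C@H]([C@@H](C)CC/C=C(\C)CO[Si](c2ccccc2)(c2ccccc2)C(C)(C)C)CC1
F5 | step 8 | methyl 2-[(1S,6S)-6-[(2S,5E)-7-[(tert-butyldiphenylsilyl)oxy]-6-methylhept-5-en-2-yl]-2-ethylidene-3-oxocyclohexyl]acetate | O=C1C(=CC)[C@@H](CC(=O)OC)[C@H]([C@@H](C)CC/C=C(\C)CO[Si](c2ccccc2)(c2ccccc2)C(C)(C)C)CC1
F6 | step 12 | methyl 2-[(1S,6S)-2-[2-(9-borabicyclo[3.3.1]nonan-9-yl)ethyl]-6-[(2S,5E)-7-[(tert-butyldiphenylsilyl)oxy]-6-methylhept-5-en-2-yl]-3-methylcyclohex-2-en-1-yl]acetate | CC1=C(CCB2C3CCCC2CCC3)[C@@H](CC(=O)OC)[C@H]([C@@H](C)CC/C=C(\C)CO[Si](c2ccccc2)(c2ccccc2)C(C)(C)C)CC1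
F7 | step 12 | methyl 2-[(1S,6S)-2-[3-({[tert-butyl(dimethyl)silyl]oxy}methyl)but-3-en-1-yl]-6-[(2S,5E)-7-[(tert-butyldiphenylsilyl)oxy]-6-methylhept-5-en-2-yl]-3-methylcyclohex-2-en-1-yl]acetate | CC1=C(CCC(=C)CO[Si](C)(C)C(C)(C)C)[C@@H](CC(=O)OC)[C@H]([C@@H](C)CC/C=C(\C)CO[Si](c2ccccc2)(c2ccccc2)C(C)(C)C)CC1
F8 | step 12 | methyl 2-[(1S,6S)-6-[(2S,5E)-7-[(tert-butyldiphenylsilyl)oxy]-6-methylhept-5-en-2-yl]-2-[3-(hydroxymethyl)but-3-en-1-yl]-3-methylcyclohex-2-en-1-yl]acetate | CC1=C(CCC(=C)CO)[C@@H](CC(=O)OC)[C@H]([C@@H](C)CC/C=C(\C)CO[Si](c2ccccc2)(c2ccccc2)C(C)(C)C)CC1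
F9 | step 12 | methyl 2-[(1S,6S)-2-[3-(bromomethyl)but-3-en-1-yl]-6-[(2S,5E)-7-[(tert-butyldiphenylsilyl)oxy]-6-methylhept-5-en-2-yl]-3-methylcyclohex-2-en-1-yl]acetate | CC1=C(CCC(=C)CBr)[C@@H](CC(=O)OC)[C@H]([C@@H](C)CC/C=C(\C)CO[Si](c2ccccc2)(c2ccccc2)C(C)(C)C)CC1
F10 | step 14 | 2-[(1S,6S)-6-[(2S,5E)-7-[(tert-butyldiphenylsilyl)oxy]-6-methylhept-5-en-2-yl]-2-ethenyl-3-methylcyclohex-2-en-1-yl]acetic acid | CC1=C(C=C)[C@@H](CC(=O)O)[C@H]([C@@H](C)CC/C=C(\C)CO[Si](c2ccccc2)(c2ccccc2)C(C)(C)C)CC1
F11 | step 14 | (4S)-4-benzyl-3-{2-[(1S,6S)-6-[(2S,5E)-7-[(tert-butyldiphenylsilyl)oxy]-6-methylhept-5-en-2-yl]-2-ethenyl-3-methylcyclohex-2-en-1-yl]acetyl}-1,3-oxazolidin-2-one | CC1=C(C=C)[C@@H](CC(=O)N2[C@@H](Cc3ccccc3)COC2=O)[C@H]([C@@H](C)CC/C=C(\C)CO[Si](c4ccccc4)(c4ccccc4)C(C)(C)C)CC1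
F12 | step 14 | (4S)-4-benzyl-3-{(2S)-4-bromo-2-[(1R,6S)-6-[(2S,5E)-7-[(tert-butyldiphenylsilyl)oxy]-6-methylhept-5-en-2-yl]-2-ethenyl-3-methylcyclohex-2-en-1-yl]pent-4-enoyl}-1,3-oxazolidin-2-one | CC1=C(C=C)[C@@H]([C@H](CC(Br)=C)C(=O)N2[C@@H](Cc3ccccc3)COC2=O)[C@H]([C@@H](C)CC/C=C(\C)CO[Si](c4ccccc4)(c4ccccc4)C(C)(C)C)CC1
F13 | step 14 | (2S)-4-bromo-2-[(1R,6S)-6-[(2S,5E)-7-[(tert-butyldiphenylsilyl)oxy]-6-methylhept-5-en-2-yl]-2-ethenyl-3-methylcyclohex-2-en-1-yl]-N-methoxy-N-methylpent-4-enamide | CC1=C(C=C)[C@@H]([C@H](CC(Br)=C)C(=O)N(C)OC)[C@H]([C@@H](C)CC/C=C(\C)CO[Si](c2ccccc2)(c2ccccc2)C(C)(C)C)CC1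
F14 | step 14 | (2S)-2-[(1R,6S)-2-[2-(9-borabicyclo[3.3.1]nonan-9-yl)ethyl]-6-[(2S,5E)-7-[(tert-butyldiphenylsilyl)oxy]-6-methylhept-5-en-2-yl]-3-methylcyclohex-2-en-1-yl]-4-bromo-N-methoxy-N-methylpent-4-enamide | CC1=C(CCB2C3CCCC2CCC3)[C@@H]([C@H](CC(Br)=C)C(=O)N(C)OC)[C@H]([C@@H](C)CC/C=C(\C)CO[Si](c2ccccc2)(c2ccccc2)C(C)(C)C)CC1
F15 | step 14 | (4S,4aR,5S)-4-[(2S,5E)-7-[(tert-butyldiphenylsilyl)oxy]-6-methylhept-5-en-2-yl]-N-methoxy-N,1-dimethyl-7-methylidene-3,4,4a,5,6,7,8,9-octahydro-2H-benzo[7]annulene-5-carboxamide | CC1=C2CCC(=C)C[C@H](C(=O)N(C)OC)[C@H]2[C@H]([C@@H](C)CC/C=C(\C)CO[Si](c3ccccc3)(c3ccccc3)C(C)(C)C)CC1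
F16 | step 15 | methyl 2-[(1S,6S)-6-[(2S,5E)-7-[(tert-butyldiphenylsilyl)oxy]-6-methylhept-5-en-2-yl]-3-methyl-2-(3-methylidenepent-4-en-1-yl)cyclohex-2-en-1-yl]acetate | CC1=C(CCC(=C)C=C)[C@@H](CC(=O)OC)[C@H]([C@@H](C)CC/C=C(\C)CO[Si](c2ccccc2)(c2ccccc2)C(C)(C)C)CC1
F17 | step 15 | 1-[(1S,6S)-6-[(2S,5E)-7-[(tert-butyldiphenylsilyl)oxy]-6-methylhept-5-en-2-yl]-3-methyl-2-(3-methylidenepent-4-en-1-yl)cyclohex-2-en-1-yl]-3-chloropropan-2-one | CC1=C(CCC(=C)C=C)[C@@H](CC(=O)CCl)[C@H]([C@@H](C)CC/C=C(\C)CO[Si](c2ccccc2)(c2ccccc2)C(C)(C)C)CC1
A1 | alternative 1 | cyclization substrate: ring A (C2 methylene, C5 methyl carbonate, exocyclic C6=C7) joined through C25–C24 to ring C bearing CH2SO2Ph on C9, tert-butyldimethylsilyl ether | C=C1CCC(OC(=O)OC)C(=C)C[C@H]1[C@@H]2C(CS(=O)(=O)c3ccccc3)=C(C)CC[C@H]2[C@@H](C)CC/C=C(\C)CO[Si](C)(C)C(C)(C)C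
A2 | alternative 1 | target skeleton with a phenylsulfonyl group on C8, tert-butyldimethylsilyl ether | C=C1CCC=C2C[C@H](S(=O)(=O)c4ccccc4)C3=C(C)CC[C@@H]([C@@H](C)CC/C=C(\C)CO[Si](C)(C)C(C)(C)C)[C@@H]3[C@@H]1C2
A3 | alternative 2 | chloromethyl ketone with a 3-methylidenepent-4-enyl arm on C9, tert-butyldimethylsilyl ether | ClCC(=O)C[C@@H]1C(CCC(=C)C=C)=C(C)CC[C@H]1[C@@H](C)CC/C=C(\C)CO[Si](C)(C)C(C)(C)C
A4 | alternative 2 | tricyclic C2 ketone, tert-butyldimethylsilyl ether | O=C1CCC=C2CCC3=C(C)CC[C@@H]([C@@H](C)CC/C=C(\C)CO[Si](C)(C)C(C)(C)C)[C@@H]3[C@@H]1C2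
A5 | alternative 3 | 1,6-diketone: bicyclo[4.4.1]undecenone (C9 ketone) with the C14–C13–C12–C10(=O)–C11 chain on C24, tert-butyldimethylsilyl ether | C=C1CCC=C2CCC(=O)[C@H]([C@@H](CCC(C)=O)[C@@H](C)CC/C=C(\C)CO[Si](C)(C)C(C)(C)C)[C@@H]1C2
A6 | alternative 3 | tert-butyldimethylsilyl ether of the target | C=C1CCC=C2CCC3=C(C)CC[C@@H]([C@@H](C)CC/C=C(\C)CO[Si](C)(C)C(C)(C)C)[C@@H]3[C@@H]1C2
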